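**Retrosynthetic overview**

- The target is an ent-labdane (5R,9R,10R). Its C15 acid and C16 isobutyrate are the opened, O-acylated form of the 15,16-butenolide. The last disconnection is therefore lactone opening, and the butenolide comes from a 3-substituted furan.
- The C8 methylene comes from a C8 ketone, made by hydroboration–oxidation of a C8=C9 alkene. The C9–C11 bond comes from a B-alkyl Suzuki coupling of the C9 enol triflate with a 2-(furan-3-yl)ethyl borane.
- The strategy rests on one feature: C9, C10 (with its methyl) and C5 of ring B are the carbonyl, α- and β-carbons of 2-methylcyclohex-2-enone. Ring B is bought. C4–C5 and C1–C10 are made in one conjugate addition–enolate alkylation with isopropenylmagnesium bromide and 2-(phenylsulfonyl)allyl bromide.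
- Ring order: ring B (commercial), then ring A (radical closure of C3–C4, then desulfonylation), then the butenolide ring, which is made late and opened in the last step.

Key step: step 3

Assumptions: labdane numbering (C1–C20) is used for the carbons of all intermediates. In step 3 the ligand enantiomer that gives the (2R,3R) ketone is to be fixed in a short screen; both enantiomers are accessible from D- or L-leucinol. The allyl bromide 3 is made from phenyl vinyl sulfone, because bromination–dehydrobromination of allyl phenyl sulfone would be expected to give the 1-sulfonyl isomer.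

**Step 1**
Reactants: 1 phenyl vinyl sulfone
Product: 2 2-(phenylsulfonyl)prop-2-en-1-ol
Conditions: 37% aq CH2O (3 equiv), DABCO (0.5 equiv), THF/H2O, rt
Reagents that add atoms: formaldehyde, C=O
Why: Morita–Baylis–Hillman hydroxymethylation, in which DABCO adds to the vinyl sulfone, the α-sulfonyl carbanion attacks formaldehyde and the amine is expelled again.

**Step 2**
Reactants: 2 2-(phenylsulfonyl)prop-2-en-1-ol
Product: 3 3-bromo-2-(phenylsulfonyl)prop-1-ene
Conditions: PBr3 (0.4 equiv), Et2O, 0 °C
Reagents that add atoms: phosphorus tribromide, BrP(Br)Br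
Why: bromination of a primary allylic alcohol with PBr3, where direct (SN2) and allylic (SN2′) displacement give the same product because the allyl unit is symmetric.

**Step 3**
Reactants: 4 2-methylcyclohex-2-en-1-one; 5 isopropenylmagnesium bromide; 3 3-bromo-2-(phenylsulfonyl)prop-1-ene
Product: 7 (2R,3R)-2-methyl-2-[2-(phenylsulfonyl)prop-2-en-1-yl]-3-(prop-1-en-2-yl)cyclohexan-1-one, via magnesium enolate 6 (not isolated)
Conditions: Cu(OTf)2 (3 mol%), chiral imidazolinium salt L* (4 mol%; 1-mesityl-3-(1-hydroxy-4-methylpentan-2-yl)-4,5-dihydroimidazolium hexafluorophosphate, NHC precursor), 5 (1.3 equiv), Et2O, −30 °C; then 3 (1.6 equiv), THF/DMPU, −30 → 0 °C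
Reagents that add atoms: none
Why: The Grignard reagent reduces the divalent copper salt and deprotonates the imidazolinium salt to give a chiral NHC-bound monovalent organocopper species, which complexes the enone, adds oxidatively at the β-carbon (C5) to a trivalent copper enolate and reductively eliminates to form C4–C5 and magnesium enolate 6. The enolate then attacks through its methyl-bearing carbon (C10) the CH2 terminus of the vinyl sulfone in 3 and expels bromide, forming C1–C10 and the quaternary centre. The closest known reaction type is the copper-catalysed enantioselective conjugate addition of Grignard reagents to 2-methylcyclohex-2-enone with in situ alkylation of the magnesium enolate by allylic or benzylic halides. No ring is closed in this step. The C5 centre is set by ligand-controlled choice of the enone face; the C10 centre is set by the substrate, because allylic 1,2-strain with the enolate methyl holds the isopropenyl group pseudoaxial and the electrophile enters anti to it, giving the trans C1/C4 relationship. The step needs 1,4- over 1,2-addition (secured by copper), C- over O-alkylation (soft Michael-type acceptor, DMPU) and mono-alkylation (the regiospecifically formed enolate gives a quaternary carbon that cannot re-enolise).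

**Step 4**
Reactants: 7 (2R,3R)-2-methyl-2-[2-(phenylsulfonyl)prop-2-en-1-yl]-3-(prop-1-en-2-yl)cyclohexan-1-one
Product: 8 (4aR,8aR)-5,5,8a-trimethyl-7-(phenylsulfonyl)octahydronaphthalen-1(2H)-one (mixture of epimers at the sulfonyl carbon, labdane C2)
Conditions: Fe(acac)3 (30 mol%), PhSiH3 (2.5 equiv), EtOH/(CH2OH)2 5:1, 60 °C
Reagents that add atoms: none
Why: metal-hydride hydrogen-atom transfer (Mukaiyama-type) to the electron-rich isopropenyl group gives the tertiary C4 radical, which adds 6-endo (Giese addition) to the unsubstituted C3 terminus of the vinyl sulfone before the α-sulfonyl radical is reduced and protonated, so that the trans C1/C4 relationship from step 3 becomes the trans ring fusion of ring A while the new C2 centre is inconsequential.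

**Step 5**
Reactants: 8 (4aR,8aR)-5,5,8a-trimethyl-7-(phenylsulfonyl)octahydronaphthalen-1(2H)-one
Product: 9 (4aR,8aR)-5,5,8a-trimethyloctahydronaphthalen-1(2H)-one
Conditions: 6% Na/Hg, Na2HPO4, MeOH/THF, −20 → 0 °C
Reagents that add atoms: none
Why: reductive desulfonylation by electron transfer from sodium amalgam, in which the sulfone radical anion loses benzenesulfinate and the C2 radical is reduced and protonated, while the hindered C9 ketone next to the quaternary carbon is expected to survive the buffered conditions and no stereocentre is touched.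

**Step 6**
Reactants: 9 (4aR,8aR)-5,5,8a-trimethyloctahydronaphthalen-1(2H)-one
Product: 11 (4aR,8aR)-5,5,8a-trimethyl-3,4,4a,5,6,7,8,8a-octahydronaphthalen-1-yl trifluoromethanesulfonate, via potassium enolate 10 (not isolated)
Conditions: KN(SiMe3)2 (1.2 equiv), THF, −78 °C; then PhNTf2 (1.3 equiv), −78 → 0 °C
Reagents that add atoms: N-phenylbis(trifluoromethanesulfonimide), O=S(=O)(N(c1ccccc1)S(=O)(=O)C(F)(F)F)C(F)(F)F
Why: enol triflate formation, which is regiospecific because only C8 carries α-hydrogens (C10 is quaternary), so a single enolate forms and is O-sulfonylated.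

**Step 7**
Reactants: 12 furan-3-carbaldehyde
Product: 13 3-vinylfuran
Conditions: Ph3PCH3Br (1.2 equiv), KOtBu (1.15 equiv), Et2O, 0 °C → rt; distilled and kept as a THF solution
Reagents that add atoms: methyltriphenylphosphonium bromide, C[P+](c1ccccc1)(c1ccccc1)c1ccccc1.[Br-]
Why: Wittig methylenation of an aromatic aldehyde, with the volatile and polymerisable diene handled only in solution.

**Step 8**
Reactants: 13 3-vinylfuran; 11 (4aR,8aR)-5,5,8a-trimethyl-3,4,4a,5,6,7,8,8a-octahydronaphthalen-1-yl trifluoromethanesulfonate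
Product: 15 3-{2-[(4aR,8aR)-5,5,8a-trimethyl-3,4,4a,5,6,7,8,8a-octahydronaphthalen-1-yl]ethyl}furan, via alkyl-9-BBN 14 (not isolated)
Conditions: 13 (1.5 equiv), 9-BBN-H (0.5 M in THF), 0 °C → rt; then 11, PdCl2(dppf) (5 mol%), AsPh3 (5 mol%), Cs2CO3 (3 equiv), DMF/THF/H2O, 50 °C
Reagents that add atoms: none
Why: anti-Markovnikov hydroboration of the vinyl group with 9-BBN followed by B-alkyl Suzuki–Miyaura coupling, in which zerovalent palladium inserts into the C9–OTf bond, the base-activated borate transfers the primary alkyl group and reductive elimination forms C9–C11.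

**Step 9**
Reactants: 15 3-{2-[(4aR,8aR)-5,5,8a-trimethyl-3,4,4a,5,6,7,8,8a-octahydronaphthalen-1-yl]ethyl}furan
Product: 17 (1S,2S,4aR,8aR)-1-[2-(furan-3-yl)ethyl]-5,5,8a-trimethyldecahydronaphthalen-2-ol, via C8 alkylborane 16 (not isolated)
Conditions: BH3·SMe2 (2 equiv), THF, 0 °C → rt; then 3 M NaOH, 30% H2O2, 0 °C → rt
Reagents that add atoms: hydrogen peroxide, OO
Why: hydroboration–oxidation, in which borane adds syn to the trisubstituted C8=C9 alkene with boron on the less substituted C8 and from the face opposite the axial C10 methyl, setting C9–H trans to that methyl (side chain cis to it, as in the target) and giving the C8 carbinol with retention on oxidation, while the aromatic furan reacts much more slowly than the alkene.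

**Step 10**
Reactants: 17 (1S,2S,4aR,8aR)-1-[2-(furan-3-yl)ethyl]-5,5,8a-trimethyldecahydronaphthalen-2-ol
Product: 18 (1S,4aR,8aR)-1-[2-(furan-3-yl)ethyl]-5,5,8a-trimethyloctahydronaphthalen-2(1H)-one
Conditions: Dess–Martin periodinane (1.5 equiv), NaHCO3, CH2Cl2, 0 °C → rt
Reagents that add atoms: none
Why: Dess–Martin oxidation of the secondary alcohol under buffered conditions that leave the furan and the C9 centre (already the equatorial, thermodynamically preferred epimer) untouched.

**Step 11**
Reactants: 18 (1S,4aR,8aR)-1-[2-(furan-3-yl)ethyl]-5,5,8a-trimethyloctahydronaphthalen-2(1H)-one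
Product: 19 3-{2-[(1R,4aR,8aR)-5,5,8a-trimethyl-2-methylidenedecahydronaphthalen-1-yl]ethyl}furan
Conditions: Ph3PCH3Br (3 equiv), KOtBu (2.8 equiv), toluene, rt → 60 °C
Reagents that add atoms: methyltriphenylphosphonium bromide, C[P+](c1ccccc1)(c1ccccc1)c1ccccc1.[Br-]
Why: Wittig methylenation of the C8 ketone installs C17, and any enolisation towards C9 can only return the equatorial side chain, which is the required configuration.

**Step 12**
Reactants: 19 3-{2-[(1R,4aR,8aR)-5,5,8a-trimethyl-2-methylidenedecahydronaphthalen-1-yl]ethyl}furan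
Product: 21 5-hydroxy-4-{2-[(1R,4aR,8aR)-5,5,8a-trimethyl-2-methylidenedecahydronaphthalen-1-yl]ethyl}furan-2(5H)-one (epimers at the hemiacetal carbon C16), via furan endoperoxide 20 (not isolated)
Conditions: O2, visible light, tetraphenylporphyrin (cat), i-Pr2NEt (5 equiv), CH2Cl2, −78 °C
Reagents that add atoms: dioxygen, O=O
Why: singlet-oxygen [4+2] cycloaddition to the furan followed by base-induced fragmentation of the endoperoxide (Kornblum–DeLaMare type), in which the hindered amine removes the less hindered C15–H so that the carbonyl ends at C15 and the hydroxyl at C16, the 1,1-disubstituted C8=C17 alkene being far slower in the ene reaction at −78 °C.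

**Step 13**
Reactants: 21 5-hydroxy-4-{2-[(1R,4aR,8aR)-5,5,8a-trimethyl-2-methylidenedecahydronaphthalen-1-yl]ethyl}furan-2(5H)-one
Product: 23 4-{2-[(1R,4aR,8aR)-5,5,8a-trimethyl-2-methylidenedecahydronaphthalen-1-yl]ethyl}furan-2(5H)-one, via sodium hydroxy-enoate 22 (not isolated)
Conditions: NaBH4 (2 equiv), EtOH, 0 °C; then 1 M HCl to pH 3, rt
Reagents that add atoms: none
Why: borohydride reduction of the hydroxybutenolide through its ring-opened (Z)-4-oxo-enoate form, followed by lactonisation of the (Z)-4-hydroxy-enoate on acidification, which removes the C16 stereocentre and fixes the C13=C14 geometry inside the ring.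

**Step 14**
Reactants: 23 4-{2-[(1R,4aR,8aR)-5,5,8a-trimethyl-2-methylidenedecahydronaphthalen-1-yl]ethyl}furan-2(5H)-one
Product: 25 (2Z)-3-{[(2-methylpropanoyl)oxy]methyl}-5-[(1R,4aR,8aR)-5,5,8a-trimethyl-2-methylidenedecahydronaphthalen-1-yl]pent-2-enoic acid, via potassium hydroxy-enoate 24 (not isolated)
Conditions: KOH (1.05 equiv), THF/H2O, rt; evaporate, azeotrope with toluene; KN(SiMe3)2 (1.05 equiv), THF/DMPU, −78 °C; (i-PrCO)2O (1.2 equiv), −78 → 0 °C; cold dilute HCl to pH 3–4
Reagents that add atoms: potassium hydroxide, [K+].[OH-]; 2-methylpropanoic anhydride, CC(C)C(=O)OC(=O)C(C)C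
Why: lactone saponification followed by alkoxide acylation, in which the (Z)-4-hydroxy-enoate salt cannot relactonise while its carboxylate is unactivated and its potassium alkoxide should be acylated by the anhydride far faster than the carboxylate, so the C16 oxygen is capped first, the Z geometry is inherited from the ring and acidification frees the acid.

**Compound list**

1 | phenyl vinyl sulfone | C=CS(=O)(=O)c1ccccc1 | starting material
2 | 2-(phenylsulfonyl)prop-2-en-1-ol | C=C(CO)S(=O)(=O)c1ccccc1 | intermediate
3 | 3-bromo-2-(phenylsulfonyl)prop-1-ene | C=C(CBr)S(=O)(=O)c1ccccc1 | intermediate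
4 | 2-methylcyclohex-2-en-1-one | CC1=CCCCC1=O | starting material
5 | isopropenylmagnesium bromide | CC(=C)[Mg]Br | starting material
6 | bromomagnesium (3R)-2-methyl-3-(prop-1-en-2-yl)cyclohex-1-en-1-olate | CC1=C(O[Mg]Br)CCC[C@@H]1C(C)=C | intermediate (not isolated)
7 | (2R,3R)-2-methyl-2-[2-(phenylsulfonyl)prop-2-en-1-yl]-3-(prop-1-en-2-yl)cyclohexan-1-one | O=C1CCC[C@H](C(C)=C)[C@@]1(C)CC(=C)S(=O)(=O)c1ccccc1 | intermediate
8 | (4aR,8aR)-5,5,8a-trimethyl-7-(phenylsulfonyl)octahydronaphthalen-1(2H)-one, C7 epimers | O=C1CCC[C@@H]2C(C)(C)CC(S(=O)(=O)c3ccccc3)C[C@@]12C | intermediate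
9 | (4aR,8aR)-5,5,8a-trimethyloctahydronaphthalen-1(2H)-one | O=C1CCC[C@@H]2C(C)(C)CCC[C@@]12C | intermediate
10 | potassium (4aR,8aR)-5,5,8a-trimethyl-3,4,4a,5,6,7,8,8a-octahydronaphthalen-1-olate | [K+].[O-]C1=CCC[C@@H]2C(C)(C)CCC[C@@]12C | intermediate (not isolated)
11 | (4aR,8aR)-5,5,8a-trimethyl-3,4,4a,5,6,7,8,8a-octahydronaphthalen-1-yl trifluoromethanesulfonate | O=S(=O)(OC1=CCC[C@@H]2C(C)(C)CCC[C@@]12C)C(F)(F)F | intermediate
12 | furan-3-carbaldehyde | O=Cc1ccoc1 | starting material
13 | 3-vinylfuran | C=Cc1ccoc1 | intermediate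
14 | 9-[2-(furan-3-yl)ethyl]-9-borabicyclo[3.3.1]nonane | C(Cc1ccoc1)B1C2CCCC1CCC2 | intermediate (not isolated)
15 | 3-{2-[(4aR,8aR)-5,5,8a-trimethyl-3,4,4a,5,6,7,8,8a-octahydronaphthalen-1-yl]ethyl}furan | C(Cc1ccoc1)C1=CCC[C@@H]2C(C)(C)CCC[C@@]12C | intermediate
16 | C8 monoalkylborane of 15 (BH2 on C8 and H on C9, both on the face opposite the C10 methyl) | B[C@H]1CC[C@@H]2C(C)(C)CCC[C@@]2(C)[C@@H]1CCc1ccoc1 | intermediate (not isolated)
17 | (1S,2S,4aR,8aR)-1-[2-(furan-3-yl)ethyl]-5,5,8a-trimethyldecahydronaphthalen-2-ol | O[C@H]1CC[C@@H]2C(C)(C)CCC[C@@]2(C)[C@@H]1CCc1ccoc1 | intermediate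
18 | (1S,4aR,8aR)-1-[2-(furan-3-yl)ethyl]-5,5,8a-trimethyloctahydronaphthalen-2(1H)-one | O=C1CC[C@@H]2C(C)(C)CCC[C@@]2(C)[C@@H]1CCc1ccoc1 | intermediate
19 | 3-{2-[(1R,4aR,8aR)-5,5,8a-trimethyl-2-methylidenedecahydronaphthalen-1-yl]ethyl}furan | C=C1CC[C@@H]2C(C)(C)CCC[C@@]2(C)[C@@H]1CCc1ccoc1 | intermediate
20 | 2,5-endoperoxide of furan 19 (2,3,7-trioxabicyclo[2.2.1]hept-5-ene carrying the side chain on C5) | C=C1CC[C@@H]2C(C)(C)CCC[C@@]2(C)[C@@H]1CCC1=CC2OOC1O2 | intermediate (not isolated)
21 | 5-hydroxy-4-{2-[(1R,4aR,8aR)-5,5,8a-trimethyl-2-methylidenedecahydronaphthalen-1-yl]ethyl}furan-2(5H)-one, C5 epimers | C=C1CC[C@@H]2C(C)(C)CCC[C@@]2(C)[C@@H]1CCC1=CC(=O)OC1O | intermediate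
22 | sodium (2Z)-3-(hydroxymethyl)-5-[(1R,4aR,8aR)-5,5,8a-trimethyl-2-methylidenedecahydronaphthalen-1-yl]pent-2-enoate | C=C1CC[C@@H]2C(C)(C)CCC[C@@]2(C)[C@@H]1CC/C(=C/C(=O)[O-])CO.[Na+] | intermediate (not isolated)
23 | 4-{2-[(1R,4aR,8aR)-5,5,8a-trimethyl-2-methylidenedecahydronaphthalen-1-yl]ethyl}furan-2(5H)-one | C=C1CC[C@@H]2C(C)(C)CCC[C@@]2(C)[C@@H]1CCC1=CC(=O)OC1 | intermediate
24 | potassium (2Z)-3-(hydroxymethyl)-5-[(1R,4aR,8aR)-5,5,8a-trimethyl-2-methylidenedecahydronaphthalen-1-yl]pent-2-enoate | C=C1CC[C@@H]2C(C)(C)CCC[C@@]2(C)[C@@H]1CC/C(=C/C(=O)[O-])CO.[K+] | intermediate (not isolated)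
25 | (2Z)-3-{[(2-methylpropanoyl)oxy]methyl}-5-[(1R,4aR,8aR)-5,5,8a-trimethyl-2-methylidenedecahydronaphthalen-1-yl]pent-2-enoic acid | C=C1CC[C@@H]2C(C)(C)CCC[C@@]2(C)[C@@H]1CC/C(=C/C(=O)O)COC(=O)C(C)C | target

**Step count**

Total: 14 steps. Longest linear sequence: 13 steps (1 → 25 through steps 1–6 and 8–14; 11 steps from enone 4).

**Steps most likely to fail**

1. Step 3. Face selection in the transfer of an alkenyl group may be insufficient. Capture of the magnesium enolate may also be incomplete or unselective (proton transfer, O-alkylation, or attack of a second enolate on the vinyl sulfone of the product). The fallback sets out from 4 (with 5) and returns at 7. The copper-catalysed addition is run in the presence of Me3SiCl, so that the enolate is silylated as it forms and trimethyl{[(3R)-2-methyl-3-(prop-1-en-2-yl)cyclohex-1-en-1-yl]oxy}silane F1 is isolated and its enantiomeric purity assayed on its own. MeLi in THF at 0 °C then releases lithium (3R)-2-methyl-3-(prop-1-en-2-yl)cyclohex-1-en-1-olate F2 regiospecifically, and this is alkylated with 3 at −78 °C in THF/DMPU to give 7. Sulfone 8 is expected to be crystalline and would offer a point for enrichment by recrystallisation.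

2. Step 8. Alkyl transfer from boron to the hindered vinylpalladium intermediate next to the C10 quaternary carbon may be slow, which would allow hydrolysis of the triflate back to 9 and protodeboronation of 14. The fallback sets out from 13 and returns at 15. The 9-BBN adduct 14 is oxidised (NaOH, H2O2) to 2-(furan-3-yl)ethan-1-ol F3. This is converted with I2, PPh3 and imidazole into 3-(2-iodoethyl)furan F4. Zinc insertion (Zn dust, LiCl, THF) gives [2-(furan-3-yl)ethyl]zinc iodide F5. A base-free Negishi coupling of F5 with triflate 11 (Pd(OAc)2, SPhos, THF, rt → 50 °C) then gives 15.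

3. Step 14. The anhydride may activate the carboxylate before the C16 oxygen is acylated, for example if alkoxide formation from the poorly soluble salt is incomplete. That would lead to relactonisation to 23. The fallback sets out from 23 and returns at 25. Salt 24 is made as in the main route and alkylated on the carboxylate with allyl bromide in DMF to give allyl (2Z)-3-(hydroxymethyl)-5-[(1R,4aR,8aR)-5,5,8a-trimethyl-2-methylidenedecahydronaphthalen-1-yl]pent-2-enoate F6. F6 is acylated at once with isobutyryl chloride, pyridine and DMAP in CH2Cl2 at 0 °C to give allyl (2Z)-3-{[(2-methylpropanoyl)oxy]methyl}-5-[(1R,4aR,8aR)-5,5,8a-trimethyl-2-methylidenedecahydronaphthalen-1-yl]pent-2-enoate F7. The allyl ester is removed with Pd(PPh3)4 (2 mol%) and morpholine in THF at 0 °C; the unhindered allyl ester should ionise faster than the trisubstituted allylic isobutyrate at C16.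

**Further compounds**

F1 | step 3 | trimethyl{[(3R)-2-methyl-3-(prop-1-en-2-yl)cyclohex-1-en-1-yl]oxy}silane | CC1=C(O[Si](C)(C)C)CCC[C@@H]1C(C)=C
F2 | step 3 | lithium (3R)-2-methyl-3-(prop-1-en-2-yl)cyclohex-1-en-1-olate | CC1=C(O[Li])CCC[C@@H]1C(C)=C
F3 | step 8 | 2-(furan-3-yl)ethan-1-ol | OCCc1ccoc1
F4 | step 8 | 3-(2-iodoethyl)furan | ICCc1ccoc1
F5 | step 8 | [2-(furan-3-yl)ethyl]zinc iodide | I[Zn]CCc1ccoc1
F6 | step 14 | allyl (2Z)-3-(hydroxymethyl)-5-[(1R,4aR,8aR)-5,5,8a-trimethyl-2-methylidenedecahydronaphthalen-1-yl]pent-2-enoate | C=C1CC[C@@H]2C(C)(C)CCC[C@@]2(C)[C@@H]1CC/C(=C/C(=O)OCC=C)CO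
F7 | step 14 | allyl (2Z)-3-{[(2-methylpropanoyl)oxy]methyl}-5-[(1R,4aR,8aR)-5,5,8a-trimethyl-2-methylidenedecahydronaphthalen-1-yl]pent-2-enoate | C=C1CC[C@@H]2C(C)(C)CCC[C@@]2(C)[C@@H]1CC/C(=C/C(=O)OCC=C)COC(=O)C(C)C
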